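## Structural features

Blepharocalyxin B has three parts. Ring A is a pentasubstituted benzene (A1 acyl, A2 OH, A3 side chain, A4 OH, A5 H, A6 OMe). The C7 ketone joins A1 to C3 of an oxane (O1, C2–C6). A seven-carbon side chain (C1''–C7'') hangs on A3. The oxane carries four stereocentres in a row of three plus one: C2 (aryl), C3 (acyl) and C4 (E-styryl, C8=C9) are contiguous, and C6 (2-arylethyl) sits across O1. Read from the stereodescriptors, the C3, C4 and C6 substituents are mutually cis and the C2 aryl group is trans to them, so the ring is 2,6-trans, (2R,3R,4S,6S), and cannot be all-equatorial. The side chain has a diarylmethine centre C1'' (R) and a carbinol C5'' (S), 1,5-related across the E-olefin C2''=C3''. Fragile features are the benzylic C2–O1 ether β to the ketone (E1cB opening, then chalcone/flavanone chemistry), the epimerisable C3, the acid-ionisable p-oxybenzylic C2 and the doubly benzylic, allylic C1''–H. The real difficulties are the contra-thermodynamic oxane, the remote C1''/C5'' relation, and the union of two hindered halves at A1–C7. The key step exploits the unit A3–C1''–C2''=C3''–C4''–C5'': it is a 1-arylbutadiene (C1''–C4'') that has gained an aryl group at C1'' and an aldehyde carbon at C4''.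

## Logic of the disconnections

37 ⇒ 36 ⇒ 35. Only O–Si and O–CH2OMe bonds are cut. The acetals are removed first, while every aryl oxygen is still silylated, so that no free p-hydroxybenzyl ether meets a Lewis acid; the six silyl groups go last under buffered fluoride. Nothing is gained in skeleton. The demand is that neither step opens C2–O1 or epimerises C3.

35 ⇒ 34 ⇒ 14 + 31. The A1–C7 bond is cut because it divides the molecule into two halves of similar size and because A1 of a symmetric ring A can be addressed by bromination. The ketone is taken back to a carbinol so that the bond forms by carbonyl addition. The demand is a weakly basic aryl-metal that adds to a hindered, enolisable β-alkoxy aldehyde, formed by halogen–metal exchange faster than C1''–H is deprotonated.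

14 ⇒ 13 ⇒ 12. C–Br and O–Si are cut. In 12 ring A is symmetric about the A3–A6 axis, so A1 and A5 are equivalent and monobromination needs no regiocontrol. The demand is that the trioxygenated ring reacts before the olefin and the silyloxyphenyl rings.

12 ⇒ 6 + 9 + 10. C4''–C5'' and C1''–aryl are cut together. The whole side chain with both stereocentres and the E-olefin then falls to a diene, an aldehyde and an arylboronic acid, each two or three steps from commerce. The demand is 1,4-regioselectivity, E-geometry, and control of a 1,5-relation by one chiral catalyst.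

6 ⇒ 4 ⇒ 2 ⇒ 1 and 9 ⇒ 8 ⇒ 7. The C1''=C2'' olefin, the formyl C–C bond and O–protecting-group bonds are cut. Lithiation between the two acetal oxygens places the carbon exactly at A3. The demand is E-selective olefination of a di-ortho-substituted aldehyde.

31 ⇒ 30 ⇒ 29 ⇒ 26. After oxidation-level changes, C3–C4 is cut in the retro-[3,3] sense, which reconnects C7 to C9 through oxygen. This converts the crowded oxane into a ten-membered lactone whose C2–O1–C6 ether is an acyclic-type linkage not subject to anomerisation. The demand is a ring-cis ketene acetal and a [3,3] shift that beats β-elimination and ionisation.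

26 ⇒ 24 ⇒ 21 + 23. The lactone C–O bond and then the C4=C8 olefin are cut. This gives an ether acid with a terminal olefin and a simple aryl vinyl carbinol that carries C9. The demands are E-selective cross-metathesis and closure of a ten-membered ring.

21 ⇒ 20 ⇒ 18 + 9; 18 ⇒ 16 ⇒ 15; 23 ⇒ 22 ⇒ 15. The C5–C6 bond is cut at an acetal carbon, and the acetal is cut to a β-hydroxy acid and the aldehyde already made for the key step. The C2 centre then controls C6 through a six-membered template. The demand is inversion at the acetal carbon without ionisation of the benzylic C2–O bond.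

## Other disconnections considered

Alternative 1: The cut is C3–C4, made through the ten-membered lactone 26. In the forward step the silyl ketene acetal undergoes a ring-contracting Ireland–Claisen rearrangement to the oxane acid A1, which is identical with 29.
- In favour: one stereospecific step of a known type closes the oxane, sets C3/C4 cis, makes the E-styryl group, and carries C2/C6 in as a preformed ether.
- Against: the lactone costs about eight steps and a medium-ring closure, and as the sole strategic step it leaves C1''/C5'' to several steps of conventional chemistry.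
- Comparison: its key step is better precedented than the nickel coupling, and on that point it is the better plan. For the oxane the two plans are equal, because the chosen route uses this very step to reach 31. For the side chain the chosen plan is shorter by several steps. The two are complementary rather than exclusive.

Alternative 2: The cut is A1–A2, so ring A is made last. The pyranone A3 is opened by Mg(OMe)2, and the resulting triketo ester undergoes Claisen cyclisation to the acylphloroglucinol A2.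
- In favour: no cryogenic aryl-metal, no bromination and no hindered carbonyl addition; here it is better than the chosen plan. The ring closure is mild.
- Against: A2 has three free ring-A phenols and only A6 must be methylated, against the usual preference for the para (A4) hydroxyl. In the open form C3 is α to a β-diketone, so epimerisation and E1cB opening of the oxane are far more likely. C1'' sits on an enolisable 1,3-dicarbonyl carbon, which invites retro-Michael loss.
- Comparison: both stereodefined halves are still needed, so nothing is saved in their preparation, and the step count is higher. On structure and mechanism it is the weaker plan for this target.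

Alternative 3: The cuts are A1–C7 and A2–O. CsF generates the aryne from the silylaryl triflate A5; the carboxylate of acid A6 adds at A2 and the acyl group shifts to A1, giving A4.
- In favour: the hindered aryl ketone and the free A2 hydroxyl arise in one operation at ambient temperature without strong base and without an oxidation, one step fewer than addition plus oxidation; here it is better than the chosen plan. The A6 methoxy group directs the oxygen to A2 as required.
- Against: A2 is also the carbon next to the bulky C1'' substituent. The aryne can be intercepted by the side-chain olefin or the C1''–H. A5 needs several steps on the finished side chain. Fluoride forbids silyl ethers, so seven acetal groups must finally be removed with acid from a molecule whose C2–O1 bond is acid-labile.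
- Comparison: equal in convergence, better by one step at the union, worse in the end-game and in chemoselectivity.

Key step: step 6

Remarks before the steps.
- Abbreviations: TBS = tert-butyldimethylsilyl; MOM = methoxymethyl; ArS = 4-(TBS-oxy)phenyl. Skeleton labels (A1–A6, O1, C2–C9, C1''–C7'') are used for all intermediates.
- Assumption: the oxane configuration is taken as 2,3-trans, 3,4-cis, 4,6-cis exactly as the descriptors say.
- Structure check: 6, 9, 10 and 12 agree with the target in connectivity, olefin geometry and configuration (7R/3S in 12 = 1''R/5''S), so no correction of the skeletons is needed. The design is tightened in three places: commercially silylated 10 and 15 and the ester 7 are used; silyl triflates are kept away from the MOM ethers; the MOM ethers are removed before the silyl ethers without protic acid.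

Step 1
Reactants: 1 5-methoxyresorcinol
Product: 2 1-methoxy-3,5-bis(methoxymethoxy)benzene
Conditions: MOMCl, i-Pr2NEt, CH2Cl2, 0 °C → rt
Reagents that add atoms: chloromethyl methyl ether, COCCl
Why: Double O-alkylation of the phenols; the MOM ethers later direct lithiation and stabilise the aryllithium by chelation.

Step 2
Reactants: 2 1-methoxy-3,5-bis(methoxymethoxy)benzene
Product: 4 4-methoxy-2,6-bis(methoxymethoxy)benzaldehyde, via aryllithium 3 (not isolated)
Conditions: n-BuLi, TMEDA, THF, 0 °C; DMF; H2O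
Reagents that add atoms: N,N-dimethylformamide, CN(C)C=O
Why: Directed ortho-metalation at the position flanked by both MOM-oxy groups (the doubly activated site), then formylation.

Step 3
Reactants: 4 4-methoxy-2,6-bis(methoxymethoxy)benzaldehyde
Product: 6 (E)-1-[4-methoxy-2,6-bis(methoxymethoxy)phenyl]buta-1,3-diene, via lithium β-oxido phosphine oxide adduct 5 (not isolated)
Conditions: allyl(diphenyl)phosphine oxide, n-BuLi, THF–HMPA, −78 °C → rt
Reagents that add atoms: allyl(diphenyl)phosphine oxide, C=CCP(=O)(c1ccccc1)c1ccccc1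
Why: Horner–Wittig olefination; α-attack of the lithiated allyl phosphine oxide in HMPA and syn-elimination of diphenylphosphinate from the threo adduct should give the E-diene.

Step 4
Reactants: 7 methyl 3-(4-hydroxyphenyl)propanoate
Product: 8 methyl 3-(ArS)propanoate
Conditions: TBSCl, imidazole, DMF, rt
Reagents that add atoms: tert-butyldimethylsilyl chloride, CC(C)(C)[Si](C)(C)Cl
Why: Silylation of the phenol; the silyl ether survives hydride, organolithium and zerovalent nickel and is removed by fluoride at the end.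

Step 5
Reactants: 8 methyl 3-(ArS)propanoate
Product: 9 3-(ArS)propanal
Conditions: i-Bu2AlH (1.05 equiv), CH2Cl2, −78 °C; MeOH, aq. potassium sodium tartrate
Reagents that add atoms: none
Why: Partial reduction of the ester; the aluminium hemiacetal is stable at −78 °C and releases the aldehyde only on work-up.

Step 6
Reactants: 6 (E)-1-[4-methoxy-2,6-bis(methoxymethoxy)phenyl]buta-1,3-diene; 9 3-(ArS)propanal; 10 4-(TBS-oxy)phenylboronic acid
Product: 12 (3S,5E,7R)-7-[4-methoxy-2,6-bis(methoxymethoxy)phenyl]-1,7-bis(ArS)hept-5-en-3-ol, via borate ester 11 (not isolated)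
Conditions: Ni(cod)2 (10 mol %), chiral spirobiindane phosphoramidite L* (12 mol %), 10 (1.5 equiv), 9 added slowly, THF–toluene, 25 → 40 °C; pH 7 buffer
Reagents that add atoms: none
Why: Proposed new method: zerovalent nickel bearing L* binds the terminal olefin of 6 and the carbonyl group of 9 and joins C4'' to the carbonyl carbon by oxidative cyclisation, giving an alkoxide-tethered syn-η3-allyl nickel species; the nickel alkoxide activates 10 through a B–O ate complex, the aryl group passes to nickel, and reductive elimination at the benzylic allyl terminus C1'' gives borate 11 with the E-olefin, which is hydrolysed on work-up. The closest known reaction type is the nickel-catalysed three-component 1,4-coupling of 1,3-dienes, aldehydes and organozinc or organoboron reagents to racemic (E)-homoallylic alcohols, together with enantioselective nickel–phosphoramidite reductive couplings of dienes and aldehydes. No ring is closed. C7 (C1'') is set by the diene face that carries nickel, because the aryl group comes from the metal, and that face is selected by L* in the oxidative cyclisation. C3 (C5'') is set in the same event by the aldehyde face: in the five-membered O–Ni–allyl chelate the 2-arylethyl group should take the position turned away from the ligand, so the 1,5-relation is decided in one intermediate and not by two independent inductions. The step needs 1,4- over 1,2-arylation, which the allyl terminus outside the chelate should secure (it is benzylic, and the twisted di-ortho-substituted ring A gives no conjugative reason to keep a styrene). It also needs the coupling to outrun direct aryl transfer to the aldehyde, which slow addition of 9 should secure. If the intrinsic 1,5-sense were the other one, the antipode of L* would still be chosen for C7 and the carbinol centre alone inverted by a Mitsunobu reaction.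

Step 7
Reactants: 12 (3S,5E,7R)-7-[4-methoxy-2,6-bis(methoxymethoxy)phenyl]-1,7-bis(ArS)hept-5-en-3-ol
Product: 13 (3S,5E,7R)-3-(TBS-oxy)-7-[4-methoxy-2,6-bis(methoxymethoxy)phenyl]-1,7-bis(ArS)hept-5-ene
Conditions: TBSCl, imidazole, DMAP (cat.), DMF, 40 °C
Reagents that add atoms: tert-butyldimethylsilyl chloride, CC(C)(C)[Si](C)(C)Cl
Why: Silylation of the secondary alcohol so that it neither consumes organolithium nor competes in the later oxidation; the chloride is used because silyl triflate with pyridine bases can attack MOM ethers.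

Step 8
Reactants: 13 (3S,5E,7R)-3-(TBS-oxy)-7-[4-methoxy-2,6-bis(methoxymethoxy)phenyl]-1,7-bis(ArS)hept-5-ene
Product: 14 (3S,5E,7R)-7-[3-bromo-4-methoxy-2,6-bis(methoxymethoxy)phenyl]-3-(TBS-oxy)-1,7-bis(ArS)hept-5-ene
Conditions: NBS (1.0 equiv), CH2Cl2, −20 → 0 °C, dark
Reagents that add atoms: N-bromosuccinimide, O=C1CCC(=O)N1Br
Why: Electrophilic aromatic bromination of the trioxygenated ring, far more nucleophilic than the olefin or the silyloxyphenyl rings; the two free positions are equivalent by rotation about A3–C1'', so one monobromide results.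

Step 9
Reactants: 15 4-(TBS-oxy)benzaldehyde
Product: 16 (1R)-1-(ArS)but-3-en-1-ol
Conditions: B-allyldiisopinocampheylborane [from (+)-Ipc2BOMe and allylmagnesium bromide], Et2O, −78 °C; ethanolamine
Reagents that add atoms: allylmagnesium bromide, C=CC[Mg]Br (allyl group, delivered through B-allyldiisopinocampheylborane, C=CCB(C1CC2CC(C1C)C2(C)C)C1CC2CC(C1C)C2(C)C)
Why: Asymmetric allylboration through a chair-like six-membered transition state; the reagent antipode from (−)-α-pinene is expected to give the 1R carbinol (future C2), and the non-oxidative work-up spares the aryl silyl ether.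

Step 10
Reactants: 16 (1R)-1-(ArS)but-3-en-1-ol
Product: 18 (3R)-3-hydroxy-3-(ArS)propanoic acid, via β-hydroxy aldehyde 17 (not isolated)
Conditions: O3, CH2Cl2–MeOH, −78 °C; PPh3; then NaClO2, NaH2PO4, 2-methyl-2-butene, t-BuOH–H2O, 0 °C
Reagents that add atoms: ozone, [O-][O+]=O; sodium chlorite, [Na+].[O-]Cl=O
Why: Ozonolysis of the terminal olefin followed by Pinnick oxidation; both are non-basic, so the aryl silyl ether and the benzylic carbinol centre are untouched.

Step 11
Reactants: 18 (3R)-3-hydroxy-3-(ArS)propanoic acid; 9 3-(ArS)propanal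
Product: 20 (2S,6R)-6-(ArS)-2-[2-(ArS)ethyl]-1,3-dioxan-4-one, via bis(trimethylsilyl) derivative 19 (not isolated)
Conditions: (Me3Si)2NH, Me3SiCl (cat.), CH2Cl2, rt, evaporate; then 9, Me3SiOTf (5 mol %), CH2Cl2, −78 °C
Reagents that add atoms: none
Why: Silyl-triflate-catalysed acetalisation of the silyl ester/silyl ether with the aldehyde; the 2,6-cis dioxanone with both substituents equatorial should form, which fixes the acetal carbon (future C6) relative to C2.

Step 12
Reactants: 20 (2S,6R)-6-(ArS)-2-[2-(ArS)ethyl]-1,3-dioxan-4-one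
Product: 21 (3R)-3-(ArS)-3-{[(3S)-1-(ArS)hex-5-en-3-yl]oxy}propanoic acid
Conditions: allyltrimethylsilane, TiCl4 (1.1 equiv), CH2Cl2, −78 °C; H2O
Reagents that add atoms: allyltrimethylsilane, C=CC[Si](C)(C)C
Why: Lewis-acid opening of the acetal C–O(acyl) bond and attack of the allylsilane anti to the departing carboxylate (inversion), the established course for chiral 1,3-dioxan-4-one acetals. This sets C6 and gives the C2–O1–C6 ether in the relative configuration that corresponds to a 2,6-trans oxane.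

Step 13
Reactants: 15 4-(TBS-oxy)benzaldehyde
Product: 22 rac-1-(ArS)prop-2-en-1-ol
Conditions: vinylmagnesium bromide, THF, −78 → 0 °C; aq. NH4Cl
Reagents that add atoms: vinylmagnesium bromide, C=C[Mg]Br
Why: Grignard addition to the aldehyde.

Step 14
Reactants: 22 rac-1-(ArS)prop-2-en-1-ol
Product: 23 (1S)-1-(ArS)prop-2-en-1-ol
Conditions: Candida antarctica lipase B (immobilised), vinyl acetate, MTBE, 30 °C, stopped just past half conversion
Reagents that add atoms: none
Why: Lipase-catalysed kinetic resolution; the enzyme should acylate the R alcohol (aryl as the large group, vinyl as the medium one) and leave the S alcohol, which carries the future C9 centre.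

Step 15
Reactants: 21 (3R)-3-(ArS)-3-{[(3S)-1-(ArS)hex-5-en-3-yl]oxy}propanoic acid; 23 (1S)-1-(ArS)prop-2-en-1-ol
Product: 24 (3R)-3-(ArS)-3-{[(3S,5E,7S)-7-hydroxy-1,7-bis(ArS)hept-5-en-3-yl]oxy}propanoic acid
Conditions: second-generation Hoveyda–Grubbs catalyst (5 mol %), 23 (3 equiv), 1,4-benzoquinone (10 mol %), CH2Cl2, 40 °C
Reagents that add atoms: none
Why: Olefin cross-metathesis between an unhindered terminal olefin and a secondary allylic alcohol, which should give the E-olefin C4=C8; benzoquinone suppresses ruthenium hydride isomerisation of the allylic alcohol.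

Step 16
Reactants: 24 (3R)-3-(ArS)-3-{[(3S,5E,7S)-7-hydroxy-1,7-bis(ArS)hept-5-en-3-yl]oxy}propanoic acid
Product: 26 (4R,6S,8E,10S)-4,10-bis(ArS)-6-[2-(ArS)ethyl]-1,5-dioxacyclodec-8-en-2-one, via mixed anhydride 25 (not isolated)
Conditions: 2-methyl-6-nitrobenzoic anhydride, DMAP, CH2Cl2 (2 mM), rt, slow addition
Reagents that add atoms: none
Why: Shiina macrolactonisation at ambient temperature; the ring ether removes transannular hydrogens from the ten-membered ring, and the mild conditions limit β-elimination of the activated β-alkoxy acyl group.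

Step 17
Reactants: 26 (4R,6S,8E,10S)-4,10-bis(ArS)-6-[2-(ArS)ethyl]-1,5-dioxacyclodec-8-en-2-one
Product: 29 (2R,3R,4S,6S)-2-(ArS)-4-[(E)-2-(ArS)ethenyl]-6-[2-(ArS)ethyl]oxane-3-carboxylic acid, via silyl ketene acetal 27 (not isolated), via trimethylsilyl ester 28 (not isolated)
Conditions: Me3SiCl–Et3N, LiN(SiMe3)2, THF, −78 °C; then toluene, 80 °C; pH 4 buffer
Reagents that add atoms: none
Why: Ring-contracting Ireland–Claisen rearrangement; the ring forces C2 cis to the ring oxygen in the ketene acetal, and with the E-olefin the [3,3] shift can run through a chair-like array that forms C3–C4 with the C7 and C8 substituents cis. The pseudo-equatorial aryl group on C9 should give the E-styryl group, and the 9S centre transfers its chirality to C3 (R) and C4 (S), while C2 and C6 are carried in unchanged. In-situ silylation keeps the β-alkoxy enolate from eliminating.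

Step 18
Reactants: 29 (2R,3R,4S,6S)-2-(ArS)-4-[(E)-2-(ArS)ethenyl]-6-[2-(ArS)ethyl]oxane-3-carboxylic acid
Product: 30 {(2R,3S,4S,6S)-2-(ArS)-4-[(E)-2-(ArS)ethenyl]-6-[2-(ArS)ethyl]oxan-3-yl}methanol
Conditions: LiAlH4, THF, 0 °C
Reagents that add atoms: none
Why: Hydride reduction of the acid; the C3 descriptor changes only because the priorities change.

Step 19
Reactants: 30 {(2R,3S,4S,6S)-2-(ArS)-4-[(E)-2-(ArS)ethenyl]-6-[2-(ArS)ethyl]oxan-3-yl}methanol
Product: 31 (2R,3R,4S,6S)-2-(ArS)-4-[(E)-2-(ArS)ethenyl]-6-[2-(ArS)ethyl]oxane-3-carbaldehyde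
Conditions: Dess–Martin periodinane, NaHCO3, CH2Cl2, 0 °C
Reagents that add atoms: none
Why: Buffered Dess–Martin oxidation, non-basic so that C3 is not epimerised and the β-alkoxy aldehyde is not opened; the aldehyde is used at once.

Step 20
Reactants: 14 (3S,5E,7R)-7-[3-bromo-4-methoxy-2,6-bis(methoxymethoxy)phenyl]-3-(TBS-oxy)-1,7-bis(ArS)hept-5-ene; 31 (2R,3R,4S,6S)-2-(ArS)-4-[(E)-2-(ArS)ethenyl]-6-[2-(ArS)ethyl]oxane-3-carbaldehyde
Product: 34 (RS)-{2,4-bis(methoxymethoxy)-6-methoxy-3-[(1R,2E,5S)-5-(TBS-oxy)-1,7-bis(ArS)hept-2-en-1-yl]phenyl}{(2R,3S,4S,6S)-2-(ArS)-4-[(E)-2-(ArS)ethenyl]-6-[2-(ArS)ethyl]oxan-3-yl}methanol, via aryllithium 32 (not isolated), via arylcerium dichloride 33 (not isolated)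
Conditions: t-BuLi (2 equiv), THF, −78 °C; CeCl3, −78 °C; then 31, −78 → −40 °C
Reagents that add atoms: none
Why: Bromine–lithium exchange is faster at −78 °C than deprotonation of C1''–H and is assisted by the ortho MOM-oxy group. Transmetalation to cerium gives a weakly basic nucleophile that adds to the hindered, enolisable aldehyde; the new carbinol centre need not be controlled because it is oxidised next.

Step 21
Reactants: 34 (RS)-{2,4-bis(methoxymethoxy)-6-methoxy-3-[(1R,2E,5S)-5-(TBS-oxy)-1,7-bis(ArS)hept-2-en-1-yl]phenyl}{(2R,3S,4S,6S)-2-(ArS)-4-[(E)-2-(ArS)ethenyl]-6-[2-(ArS)ethyl]oxan-3-yl}methanol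
Product: 35 {2,4-bis(methoxymethoxy)-6-methoxy-3-[(1R,2E,5S)-5-(TBS-oxy)-1,7-bis(ArS)hept-2-en-1-yl]phenyl}{(2R,3R,4S,6S)-2-(ArS)-4-[(E)-2-(ArS)ethenyl]-6-[2-(ArS)ethyl]oxan-3-yl}methanone
Conditions: Dess–Martin periodinane, NaHCO3, CH2Cl2, rt
Reagents that add atoms: none
Why: Oxidation of the only free alcohol to the aryl ketone under neutral conditions; both carbinol epimers converge.

Step 22
Reactants: 35 {2,4-bis(methoxymethoxy)-6-methoxy-3-[(1R,2E,5S)-5-(TBS-oxy)-1,7-bis(ArS)hept-2-en-1-yl]phenyl}{(2R,3R,4S,6S)-2-(ArS)-4-[(E)-2-(ArS)ethenyl]-6-[2-(ArS)ethyl]oxan-3-yl}methanone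
Product: 36 {2,4-dihydroxy-6-methoxy-3-[(1R,2E,5S)-5-(TBS-oxy)-1,7-bis(ArS)hept-2-en-1-yl]phenyl}{(2R,3R,4S,6S)-2-(ArS)-4-[(E)-2-(ArS)ethenyl]-6-[2-(ArS)ethyl]oxan-3-yl}methanone
Conditions: ZnBr2, n-PrSH, CH2Cl2, 0 °C, short reaction time
Reagents that add atoms: none
Why: Lewis-acid/thiol cleavage of aryl MOM ethers (the acetal carbon is transferred to sulfur) without protic acid. All aryl oxygens at C2, C9 and the side chain are still silylated, which keeps the benzylic C2–O1 bond from ionising, and any loss of the aliphatic silyl ether here is harmless.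

Step 23
Reactants: 36 {2,4-dihydroxy-6-methoxy-3-[(1R,2E,5S)-5-(TBS-oxy)-1,7-bis(ArS)hept-2-en-1-yl]phenyl}{(2R,3R,4S,6S)-2-(ArS)-4-[(E)-2-(ArS)ethenyl]-6-[2-(ArS)ethyl]oxan-3-yl}methanone
Product: 37 blepharocalyxin B
Conditions: Bu4NF, AcOH (1:1), THF, 0 °C → 40 °C
Reagents that add atoms: none
Why: Fluoride cleavage of the five aryl silyl ethers and the one alkyl silyl ether; the acetic acid buffer keeps the phenoxides protonated so that neither E1cB opening of the oxane nor epimerisation at C3 is triggered.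

Compound list

1 | 5-methoxyresorcinol | COc1cc(O)cc(O)c1 | starting material
2 | 1-methoxy-3,5-bis(methoxymethoxy)benzene | COCOc1cc(OC)cc(OCOC)c1 | intermediate
3 | [4-methoxy-2,6-bis(methoxymethoxy)phenyl]lithium | [Li]c1c(OCOC)cc(OC)cc1OCOC | intermediate
4 | 4-methoxy-2,6-bis(methoxymethoxy)benzaldehyde | O=Cc1c(OCOC)cc(OC)cc1OCOC | intermediate
5 | lithium 2-(diphenylphosphoryl)-1-[4-methoxy-2,6-bis(methoxymethoxy)phenyl]but-3-en-1-olate (diastereomer mixture, threo expected to predominate) | [Li]OC(C(C=C)P(=O)(c1ccccc1)c1ccccc1)c1c(OCOC)cc(OC)cc1OCOC | intermediate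
6 | (E)-1-[4-methoxy-2,6-bis(methoxymethoxy)phenyl]buta-1,3-diene | C=C/C=C/c1c(OCOC)cc(OC)cc1OCOC | intermediate
7 | methyl 3-(4-hydroxyphenyl)propanoate | COC(=O)CCc1ccc(O)cc1 | starting material
8 | methyl 3-[4-(tert-butyldimethylsilyloxy)phenyl]propanoate | COC(=O)CCc1ccc(O[Si](C)(C)C(C)(C)C)cc1 | intermediate
9 | 3-[4-(tert-butyldimethylsilyloxy)phenyl]propanal | O=CCCc1ccc(O[Si](C)(C)C(C)(C)C)cc1 | intermediate
10 | 4-(tert-butyldimethylsilyloxy)phenylboronic acid | OB(O)c1ccc(O[Si](C)(C)C(C)(C)C)cc1 | starting material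
11 | dihydrogen borate ester of 12 at the C3 oxygen, (3S,5E,7R) | COc1cc(OCOC)c([C@H](/C=C/C[C@@H](OB(O)O)CCc2ccc(O[Si](C)(C)C(C)(C)C)cc2)c2ccc(O[Si](C)(C)C(C)(C)C)cc2)c(OCOC)c1 | intermediate
12 | (3S,5E,7R)-7-[4-methoxy-2,6-bis(methoxymethoxy)phenyl]-1,7-bis[4-(tert-butyldimethylsilyloxy)phenyl]hept-5-en-3-ol | COc1cc(OCOC)c([C@H](/C=C/C[C@@H](O)CCc2ccc(O[Si](C)(C)C(C)(C)C)cc2)c2ccc(O[Si](C)(C)C(C)(C)C)cc2)c(OCOC)c1 | intermediate
13 | (3S,5E,7R)-3-(tert-butyldimethylsilyloxy)-7-[4-methoxy-2,6-bis(methoxymethoxy)phenyl]-1,7-bis[4-(tert-butyldimethylsilyloxy)phenyl]hept-5-ene | COc1cc(OCOC)c([C@H](/C=C/C[C@@H](O[Si](C)(C)C(C)(C)C)CCc2ccc(O[Si](C)(C)C(C)(C)C)cc2)c2ccc(O[Si](C)(C)C(C)(C)C)cc2)c(OCOC)c1 | intermediate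
14 | (3S,5E,7R)-7-[3-bromo-4-methoxy-2,6-bis(methoxymethoxy)phenyl]-3-(tert-butyldimethylsilyloxy)-1,7-bis[4-(tert-butyldimethylsilyloxy)phenyl]hept-5-ene | COc1cc(OCOC)c([C@H](/C=C/C[C@@H](O[Si](C)(C)C(C)(C)C)CCc2ccc(O[Si](C)(C)C(C)(C)C)cc2)c2ccc(O[Si](C)(C)C(C)(C)C)cc2)c(OCOC)c1Br | intermediate
15 | 4-(tert-butyldimethylsilyloxy)benzaldehyde | O=Cc1ccc(O[Si](C)(C)C(C)(C)C)cc1 | starting material
16 | (1R)-1-[4-(tert-butyldimethylsilyloxy)phenyl]but-3-en-1-ol | C=CC[C@@H](O)c1ccc(O[Si](C)(C)C(C)(C)C)cc1 | intermediate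
17 | (3R)-3-hydroxy-3-[4-(tert-butyldimethylsilyloxy)phenyl]propanal | O=CC[C@@H](O)c1ccc(O[Si](C)(C)C(C)(C)C)cc1 | intermediate
18 | (3R)-3-hydroxy-3-[4-(tert-butyldimethylsilyloxy)phenyl]propanoic acid | OC(=O)C[C@@H](O)c1ccc(O[Si](C)(C)C(C)(C)C)cc1 | intermediate
19 | trimethylsilyl (3R)-3-[4-(tert-butyldimethylsilyloxy)phenyl]-3-(trimethylsilyloxy)propanoate | C[Si](C)(C)OC(=O)C[C@@H](O[Si](C)(C)C)c1ccc(O[Si](C)(C)C(C)(C)C)cc1 | intermediate
20 | (2S,6R)-6-[4-(tert-butyldimethylsilyloxy)phenyl]-2-{2-[4-(tert-butyldimethylsilyloxy)phenyl]ethyl}-1,3-dioxan-4-one (2,6-cis) | O=C1C[C@H](c2ccc(O[Si](C)(C)C(C)(C)C)cc2)O[C@H](CCc2ccc(O[Si](C)(C)C(C)(C)C)cc2)O1 | intermediate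
21 | (3R)-3-[4-(tert-butyldimethylsilyloxy)phenyl]-3-({(3S)-1-[4-(tert-butyldimethylsilyloxy)phenyl]hex-5-en-3-yl}oxy)propanoic acid | OC(=O)C[C@@H](O[C@@H](CCc1ccc(O[Si](C)(C)C(C)(C)C)cc1)CC=C)c1ccc(O[Si](C)(C)C(C)(C)C)cc1 | intermediate
22 | rac-1-[4-(tert-butyldimethylsilyloxy)phenyl]prop-2-en-1-ol | C=CC(O)c1ccc(O[Si](C)(C)C(C)(C)C)cc1 | intermediate
23 | (1S)-1-[4-(tert-butyldimethylsilyloxy)phenyl]prop-2-en-1-ol | C=C[C@H](O)c1ccc(O[Si](C)(C)C(C)(C)C)cc1 | intermediate
24 | (3R)-3-[4-(tert-butyldimethylsilyloxy)phenyl]-3-({(3S,5E,7S)-7-hydroxy-1,7-bis[4-(tert-butyldimethylsilyloxy)phenyl]hept-5-en-3-yl}oxy)propanoic acid | OC(=O)C[C@@H](O[C@@H](CCc1ccc(O[Si](C)(C)C(C)(C)C)cc1)C/C=C/[C@H](O)c1ccc(O[Si](C)(C)C(C)(C)C)cc1)c1ccc(O[Si](C)(C)C(C)(C)C)cc1 | intermediate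
25 | mixed anhydride of 24 with 2-methyl-6-nitrobenzoic acid | Cc1cccc([N+](=O)[O-])c1C(=O)OC(=O)C[C@@H](O[C@@H](CCc1ccc(O[Si](C)(C)C(C)(C)C)cc1)C/C=C/[C@H](O)c1ccc(O[Si](C)(C)C(C)(C)C)cc1)c1ccc(O[Si](C)(C)C(C)(C)C)cc1 | intermediate
26 | (4R,6S,8E,10S)-4,10-bis[4-(tert-butyldimethylsilyloxy)phenyl]-6-{2-[4-(tert-butyldimethylsilyloxy)phenyl]ethyl}-1,5-dioxacyclodec-8-en-2-one | O=C1C[C@H](c2ccc(O[Si](C)(C)C(C)(C)C)cc2)O[C@@H](CCc2ccc(O[Si](C)(C)C(C)(C)C)cc2)C/C=C/[C@@H](c2ccc(O[Si](C)(C)C(C)(C)C)cc2)O1 | intermediate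
27 | trimethylsilyl ketene acetal of 26 (C3=C7 double bond, C2 cis to the ring oxygen; 4R,6S,8E,10S) | C[Si](C)(C)O/C1=C/[C@H](c2ccc(O[Si](C)(C)C(C)(C)C)cc2)O[C@@H](CCc2ccc(O[Si](C)(C)C(C)(C)C)cc2)C/C=C/[C@@H](c2ccc(O[Si](C)(C)C(C)(C)C)cc2)O1 | intermediate
28 | trimethylsilyl (2R,3R,4S,6S)-2-[4-(tert-butyldimethylsilyloxy)phenyl]-4-{(E)-2-[4-(tert-butyldimethylsilyloxy)phenyl]ethenyl}-6-{2-[4-(tert-butyldimethylsilyloxy)phenyl]ethyl}oxane-3-carboxylate | C[Si](C)(C)OC(=O)[C@@H]1[C@H](/C=C/c2ccc(O[Si](C)(C)C(C)(C)C)cc2)C[C@H](CCc2ccc(O[Si](C)(C)C(C)(C)C)cc2)O[C@H]1c1ccc(O[Si](C)(C)C(C)(C)C)cc1 | intermediate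
29 | (2R,3R,4S,6S)-2-[4-(tert-butyldimethylsilyloxy)phenyl]-4-{(E)-2-[4-(tert-butyldimethylsilyloxy)phenyl]ethenyl}-6-{2-[4-(tert-butyldimethylsilyloxy)phenyl]ethyl}oxane-3-carboxylic acid | OC(=O)[C@@H]1[C@H](/C=C/c2ccc(O[Si](C)(C)C(C)(C)C)cc2)C[C@H](CCc2ccc(O[Si](C)(C)C(C)(C)C)cc2)O[C@H]1c1ccc(O[Si](C)(C)C(C)(C)C)cc1 | intermediate
30 | {(2R,3S,4S,6S)-2-[4-(tert-butyldimethylsilyloxy)phenyl]-4-{(E)-2-[4-(tert-butyldimethylsilyloxy)phenyl]ethenyl}-6-{2-[4-(tert-butyldimethylsilyloxy)phenyl]ethyl}oxan-3-yl}methanol | OC[C@@H]1[C@H](/C=C/c2ccc(O[Si](C)(C)C(C)(C)C)cc2)C[C@H](CCc2ccc(O[Si](C)(C)C(C)(C)C)cc2)O[C@H]1c1ccc(O[Si](C)(C)C(C)(C)C)cc1 | intermediate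
31 | (2R,3R,4S,6S)-2-[4-(tert-butyldimethylsilyloxy)phenyl]-4-{(E)-2-[4-(tert-butyldimethylsilyloxy)phenyl]ethenyl}-6-{2-[4-(tert-butyldimethylsilyloxy)phenyl]ethyl}oxane-3-carbaldehyde | O=C[C@@H]1[C@H](/C=C/c2ccc(O[Si](C)(C)C(C)(C)C)cc2)C[C@H](CCc2ccc(O[Si](C)(C)C(C)(C)C)cc2)O[C@H]1c1ccc(O[Si](C)(C)C(C)(C)C)cc1 | intermediate
32 | aryllithium from 14 (lithium in place of bromine at A1) | COc1cc(OCOC)c([C@H](/C=C/C[C@@H](O[Si](C)(C)C(C)(C)C)CCc2ccc(O[Si](C)(C)C(C)(C)C)cc2)c2ccc(O[Si](C)(C)C(C)(C)C)cc2)c(OCOC)c1[Li] | intermediate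
33 | arylcerium dichloride from 32 (CeCl2 at A1) | COc1cc(OCOC)c([C@H](/C=C/C[C@@H](O[Si](C)(C)C(C)(C)C)CCc2ccc(O[Si](C)(C)C(C)(C)C)cc2)c2ccc(O[Si](C)(C)C(C)(C)C)cc2)c(OCOC)c1[Ce](Cl)Cl | intermediate
34 | (RS)-carbinol at C7: {2,4-bis(methoxymethoxy)-6-methoxy-3-[(1R,2E,5S)-5-(tert-butyldimethylsilyloxy)-1,7-bis(4-(tert-butyldimethylsilyloxy)phenyl)hept-2-en-1-yl]phenyl}{(2R,3S,4S,6S)-oxan-3-yl as in 30}methanol, both C7 epimers | COc1cc(OCOC)c([C@H](/C=C/C[C@@H](O[Si](C)(C)C(C)(C)C)CCc2ccc(O[Si](C)(C)C(C)(C)C)cc2)c2ccc(O[Si](C)(C)C(C)(C)C)cc2)c(OCOC)c1C(O)[C@@H]1[C@H](/C=C/c2ccc(O[Si](C)(C)C(C)(C)C)cc2)C[C@H](CCc2ccc(O[Si](C)(C)C(C)(C)C)cc2)O[C@H]1c1ccc(O[Si](C)(C)C(C)(C)C)cc1 | intermediate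
35 | ketone: {2,4-bis(methoxymethoxy)-6-methoxy-3-[(1R,2E,5S)-5-(tert-butyldimethylsilyloxy)-1,7-bis(4-(tert-butyldimethylsilyloxy)phenyl)hept-2-en-1-yl]phenyl}{(2R,3R,4S,6S)-oxan-3-yl as in 29}methanone | COc1cc(OCOC)c([C@H](/C=C/C[C@@H](O[Si](C)(C)C(C)(C)C)CCc2ccc(O[Si](C)(C)C(C)(C)C)cc2)c2ccc(O[Si](C)(C)C(C)(C)C)cc2)c(OCOC)c1C(=O)[C@@H]1[C@H](/C=C/c2ccc(O[Si](C)(C)C(C)(C)C)cc2)C[C@H](CCc2ccc(O[Si](C)(C)C(C)(C)C)cc2)O[C@H]1c1ccc(O[Si](C)(C)C(C)(C)C)cc1 | intermediate
36 | ring-A diphenol: 35 with free hydroxyl groups at A2 and A4, six silyl ethers kept | COc1cc(O)c([C@H](/C=C/C[C@@H](O[Si](C)(C)C(C)(C)C)CCc2ccc(O[Si](C)(C)C(C)(C)C)cc2)c2ccc(O[Si](C)(C)C(C)(C)C)cc2)c(O)c1C(=O)[C@@H]1[C@H](/C=C/c2ccc(O[Si](C)(C)C(C)(C)C)cc2)C[C@H](CCc2ccc(O[Si](C)(C)C(C)(C)C)cc2)O[C@H]1c1ccc(O[Si](C)(C)C(C)(C)C)cc1 | intermediate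
37 | blepharocalyxin B, {2,4-dihydroxy-3-[(1R,2E,5S)-5-hydroxy-1,7-bis(4-hydroxyphenyl)hept-2-en-1-yl]-6-methoxyphenyl}{(2R,3R,4S,6S)-2-(4-hydroxyphenyl)-4-[(E)-2-(4-hydroxyphenyl)ethenyl]-6-[2-(4-hydroxyphenyl)ethyl]oxan-3-yl}methanone | COc1cc(O)c([C@H](/C=C/C[C@@H](O)CCc2ccc(O)cc2)c2ccc(O)cc2)c(O)c1C(=O)[C@@H]1[C@H](/C=C/c2ccc(O)cc2)C[C@H](CCc2ccc(O)cc2)O[C@H]1c1ccc(O)cc1 | target

Total step count: 23. Longest linear sequence: 13 steps (4, 5, 11, 12, 15, 16, 17, 18, 19, 20, 21, 22, 23).

Least certain steps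

Step 6 (key step, Proposed new method). Most likely failures are transfer of the aryl group to the wrong allyl terminus or directly to the aldehyde, protonolysis of the allyl nickel species (reductive coupling without arylation), and weak facial control by the ligand at the crowded, di-ortho-substituted benzylic terminus. The fallback uses known chemistry, sets out from 9, 22 and 2, and returns at 12. Asymmetric allylboration of 9 with the same borane antipode as in step 9 gives (3S)-1-(ArS)hex-5-en-3-ol F1. Treatment of 22 with SOCl2 gives, by allylic transposition, (E)-1-(3-chloroprop-1-enyl)-4-(TBS-oxy)benzene F2. Lithiation of 2 as in step 2 followed by MgBr2·OEt2 gives [4-methoxy-2,6-bis(methoxymethoxy)phenyl]magnesium bromide F3. A CuCl/chiral N-heterocyclic carbene-catalysed SN2′ allylic arylation of F2 with F3 gives 2-[(1R)-1-(ArS)prop-2-enyl]-5-methoxy-1,3-bis(methoxymethoxy)benzene F4. Cross-metathesis of F4 with excess F1 (second-generation Hoveyda–Grubbs catalyst) gives 12 with the E-olefin.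

Step 17. The lactone enolate may expel the β-ether oxygen before it is silylated, the benzylic allylic C–O bond may ionise instead of shifting in concert, or the barrier may be raised because the chair-like array holds the C6 chain pseudo-axial next to C8. The fallback sets out from 21 and from the resolution of 22, and returns at 29. (1R)-1-(ArS)prop-2-enyl acetate F5, which the lipase forms beside 23, is cleaved with i-Bu2AlH to (1R)-1-(ArS)prop-2-en-1-ol F6. Esterification of 21 with F6 (DCC, DMAP) gives the diene ester (1R)-1-(ArS)prop-2-enyl (3R)-3-(ArS)-3-{[(3S)-1-(ArS)hex-5-en-3-yl]oxy}propanoate F7. Ring-closing metathesis under equilibrating conditions with the second-generation Grubbs catalyst should give the (4R,6S,8Z,10R)-lactone F8. Its ketene acetal can react only through the boat-like array, which has no C6/C8 syn-axial contact and, with the 9R centre, leads to the same acid 29.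

Step 16. Closure of the ten-membered ring may lose to oligomerisation or to β-elimination of the activated β-alkoxy acyl group. The fallback sets out from 21 and 23 and returns at 26. The ester bond is made first, intermolecularly (DCC, DMAP), giving (1S)-1-(ArS)prop-2-enyl (3R)-3-(ArS)-3-{[(3S)-1-(ArS)hex-5-en-3-yl]oxy}propanoate F9, and the ring is then closed by metathesis at high dilution. The E-isomer of the product is 26; if the Z-isomer predominates, the R-alcohol series described for step 17 is used instead.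

Step 20. The aryl-metal may act as a base toward the aldehyde (enolisation at C3 and opening of the oxane), may be quenched by C1''–H, or may fail to add for steric reasons. The fallback sets out from 29 and 14 and returns at 35. Acid 29 is converted with 1-chloro-N,N,2-trimethylprop-1-en-1-amine into (2R,3R,4S,6S)-2-(ArS)-4-[(E)-2-(ArS)ethenyl]-6-[2-(ArS)ethyl]oxane-3-carbonyl chloride F10. Aryllithium 32 is transmetalated with ZnCl2 to the arylzinc chloride F11. A Pd(PPh3)4-catalysed Negishi acylation joins F10 and F11 to give ketone 35 directly, with a non-basic nucleophile and without steps 18, 19 and 21.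

Step 22. The Lewis acid may ionise the benzylic C2–O1 bond (epimerisation to the more stable 2,6-cis oxane) or trigger opening toward chalcone/flavanone products. The fallback sets out from 35 and returns at 37. Me3SiOTf with 2,2′-bipyridyl, a buffered silyl-transfer reagent, converts the two aryl MOM ethers into the A2,A4-bis(trimethylsilyl) ether of 36, F12, which is taken without isolation of a free phenol into the fluoride conditions of step 23.

Further compounds

F1 | step 6 | (3S)-1-[4-(tert-butyldimethylsilyloxy)phenyl]hex-5-en-3-ol | C=CC[C@@H](O)CCc1ccc(O[Si](C)(C)C(C)(C)C)cc1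
F2 | step 6 | (E)-1-(3-chloroprop-1-enyl)-4-(tert-butyldimethylsilyloxy)benzene | ClC/C=C/c1ccc(O[Si](C)(C)C(C)(C)C)cc1
F3 | step 6 | [4-methoxy-2,6-bis(methoxymethoxy)phenyl]magnesium bromide | Br[Mg]c1c(OCOC)cc(OC)cc1OCOC
F4 | step 6 | 2-{(1R)-1-[4-(tert-butyldimethylsilyloxy)phenyl]prop-2-enyl}-5-methoxy-1,3-bis(methoxymethoxy)benzene | COc1cc(OCOC)c([C@H](C=C)c2ccc(O[Si](C)(C)C(C)(C)C)cc2)c(OCOC)c1
F5 | step 17 | (1R)-1-[4-(tert-butyldimethylsilyloxy)phenyl]prop-2-enyl acetate | C=C[C@@H](OC(C)=O)c1ccc(O[Si](C)(C)C(C)(C)C)cc1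
F6 | step 17 | (1R)-1-[4-(tert-butyldimethylsilyloxy)phenyl]prop-2-en-1-ol | C=C[C@@H](O)c1ccc(O[Si](C)(C)C(C)(C)C)cc1
F7 | step 17 | (1R)-1-(ArS)prop-2-enyl (3R)-3-(ArS)-3-{[(3S)-1-(ArS)hex-5-en-3-yl]oxy}propanoate | C=C[C@@H](OC(=O)C[C@@H](O[C@@H](CCc1ccc(O[Si](C)(C)C(C)(C)C)cc1)CC=C)c1ccc(O[Si](C)(C)C(C)(C)C)cc1)c1ccc(O[Si](C)(C)C(C)(C)C)cc1
F8 | step 17 | (4R,6S,8Z,10R)-4,10-bis(ArS)-6-[2-(ArS)ethyl]-1,5-dioxacyclodec-8-en-2-one | O=C1C[C@H](c2ccc(O[Si](C)(C)C(C)(C)C)cc2)O[C@@H](CCc2ccc(O[Si](C)(C)C(C)(C)C)cc2)C/C=C\[C@H](c2ccc(O[Si](C)(C)C(C)(C)C)cc2)O1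
F9 | step 16 | (1S)-1-(ArS)prop-2-enyl (3R)-3-(ArS)-3-{[(3S)-1-(ArS)hex-5-en-3-yl]oxy}propanoate | C=C[C@H](OC(=O)C[C@@H](O[C@@H](CCc1ccc(O[Si](C)(C)C(C)(C)C)cc1)CC=C)c1ccc(O[Si](C)(C)C(C)(C)C)cc1)c1ccc(O[Si](C)(C)C(C)(C)C)cc1
F10 | step 20 | (2R,3R,4S,6S)-2-(ArS)-4-[(E)-2-(ArS)ethenyl]-6-[2-(ArS)ethyl]oxane-3-carbonyl chloride | ClC(=O)[C@@H]1[C@H](/C=C/c2ccc(O[Si](C)(C)C(C)(C)C)cc2)C[C@H](CCc2ccc(O[Si](C)(C)C(C)(C)C)cc2)O[C@H]1c1ccc(O[Si](C)(C)C(C)(C)C)cc1
F11 | step 20 | arylzinc chloride from 32 (ZnCl at A1) | COc1cc(OCOC)c([C@H](/C=C/C[C@@H](O[Si](C)(C)C(C)(C)C)CCc2ccc(O[Si](C)(C)C(C)(C)C)cc2)c2ccc(O[Si](C)(C)C(C)(C)C)cc2)c(OCOC)c1[Zn]Cl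
F12 | step 22 | A2,A4-bis(trimethylsilyl) ether of 36 | COc1cc(O[Si](C)(C)C)c([C@H](/C=C/C[C@@H](O[Si](C)(C)C(C)(C)C)CCc2ccc(O[Si](C)(C)C(C)(C)C)cc2)c2ccc(O[Si](C)(C)C(C)(C)C)cc2)c(O[Si](C)(C)C)c1C(=O)[C@@H]1[C@H](/C=C/c2ccc(O[Si](C)(C)C(C)(C)C)cc2)C[C@H](CCc2ccc(O[Si](C)(C)C(C)(C)C)cc2)O[C@H]1c1ccc(O[Si](C)(C)C(C)(C)C)cc1
A1 | alternative 1 | (2R,3R,4S,6S)-2-(ArS)-4-[(E)-2-(ArS)ethenyl]-6-[2-(ArS)ethyl]oxane-3-carboxylic acid (identical with 29) | OC(=O)[C@@H]1[C@H](/C=C/c2ccc(O[Si](C)(C)C(C)(C)C)cc2)C[C@H](CCc2ccc(O[Si](C)(C)C(C)(C)C)cc2)O[C@H]1c1ccc(O[Si](C)(C)C(C)(C)C)cc1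
A2 | alternative 2 | hexasilylated acylphloroglucinol (target skeleton with free hydroxyl groups at A2, A4 and A6) | Oc1cc(O)c([C@H](/C=C/C[C@@H](O[Si](C)(C)C(C)(C)C)CCc2ccc(O[Si](C)(C)C(C)(C)C)cc2)c2ccc(O[Si](C)(C)C(C)(C)C)cc2)c(O)c1C(=O)[C@@H]1[C@H](/C=C/c2ccc(O[Si](C)(C)C(C)(C)C)cc2)C[C@H](CCc2ccc(O[Si](C)(C)C(C)(C)C)cc2)O[C@H]1c1ccc(O[Si](C)(C)C(C)(C)C)cc1
A3 | alternative 2 | 4-hydroxy-2-pyranone precursor: 3-(silylated side chain)-6-[2-oxo-2-(silylated oxan-3-yl)ethyl]-4-hydroxy-2H-pyran-2-one | O=C1OC(CC(=O)[C@@H]2[C@H](/C=C/c3ccc(O[Si](C)(C)C(C)(C)C)cc3)C[C@H](CCc3ccc(O[Si](C)(C)C(C)(C)C)cc3)O[C@H]2c2ccc(O[Si](C)(C)C(C)(C)C)cc2)=CC(O)=C1[C@H](/C=C/C[C@@H](O[Si](C)(C)C(C)(C)C)CCc1ccc(O[Si](C)(C)C(C)(C)C)cc1)c1ccc(O[Si](C)(C)C(C)(C)C)cc1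
A4 | alternative 3 | hepta-MOM ether of the target with free A2 hydroxyl | COc1cc(OCOC)c([C@H](/C=C/C[C@@H](OCOC)CCc2ccc(OCOC)cc2)c2ccc(OCOC)cc2)c(O)c1C(=O)[C@@H]1[C@H](/C=C/c2ccc(OCOC)cc2)C[C@H](CCc2ccc(OCOC)cc2)O[C@H]1c1ccc(OCOC)cc1
A5 | alternative 3 | ring-A 2-(trimethylsilyl)aryl triflate (OTf at A2, SiMe3 at A1) carrying the MOM-protected side chain | COc1cc(OCOC)c([C@H](/C=C/C[C@@H](OCOC)CCc2ccc(OCOC)cc2)c2ccc(OCOC)cc2)c(OS(=O)(=O)C(F)(F)F)c1[Si](C)(C)C
A6 | alternative 3 | (2R,3R,4S,6S)-oxane-3-carboxylic acid with three aryl MOM ethers | OC(=O)[C@@H]1[C@H](/C=C/c2ccc(OCOC)cc2)C[C@H](CCc2ccc(OCOC)cc2)O[C@H]1c1ccc(OCOC)cc1
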